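**Remarks on the chemistry (assumptions)**

- Ring C is numbered C1' (bonded to coumarin C3), C2' (=CH), C3' (C=O), C4' (C(OH)-prenyl), C5' (CH2), C6' (C=O). The carbinol carbon C4' of 20 is (R).
- Adduct 15, drawn with formyl exo, bromine endo and the configuration (1S,2R,4R), holds the C4' oxygen, the prenyl group, C3' and C5' in the same spatial order as 20. Neither furan 11 nor adduct 15 needed a structural correction.
- 6 is taken as a catalogue compound (otherwise one Knoevenagel condensation of 2-hydroxy-4-methoxybenzaldehyde with ethyl acetoacetate). 14 is not stored and is made fresh.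
- 4, 5, 7, 8, 9 and 10 are racemic at the future C4'. This carbon is sp2 in 11, so nothing is lost.

## Structural features

The molecule is a 7-methoxycoumarin (benzene ring A fused to the 2-pyranone ring B) whose C3 carries, through an sp2–sp2 bond, C1' of ring C, a cyclohex-2-ene-1,4-dione: C1'=C2'H–C3'(=O)–C4'(OH)(prenyl)–C5'H2–C6'(=O). Its only stereocentre is the (R)-configured tertiary carbinol C4', which has no neighbouring stereocentre to lean on and sits α to the C3' ketone and β to the C6' ketone. This β-hydroxy ketone is the weak point: loss of water across C4'–C5', under acid or base, would give an achiral 2-aryl-5-prenyl-1,4-benzoquinone, so the free C4' hydroxyl and the C6' carbonyl should meet only under near-neutral conditions. Also fragile are the α-ketol (acyloin shift), the ene-dione (Michael acceptor, easily reduced), the coumarin lactone with its electrophilic C4 (hydroxide, alkoxides, hydride) and the prenyl alkene (acid, electrophilic oxidants, and cyclisation onto a free C4' hydroxyl). The real difficulty is therefore to create one quaternary, oxygen-bearing stereocentre in a ring whose other five carbons are sp2 or enolisable, and to arrive at the 1,4-dione pattern without passing through conditions that aromatise ring C. The key step uses the fact that the C4' oxygen and C1' are 1,4-related across ring C: if that oxygen is bonded to both, C1'–C2'–C3'–C4' and the oxygen form a 3-oxygenated furan and C5'–C6' is a two-carbon dienophile. Cleaving the C1'–O bond afterwards from the C3' enolate returns the C4' hydroxyl and the C1'=C2' double bond in a single event.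

## Logic of the disconnections

**20 ⇒ 19.** No ring bond is cut; one carbon is put back on C6', so that the C6' carbonyl becomes C6'(OH)–CH2OH. The C6' ketone is what makes the C4' hydroxyl eliminable, so it is kept masked until the end. The gain is that 19 cannot dehydrate to a quinone and tolerates mild base. The forward C–C cleavage must run at neutral pH and must leave the C3'/C4' α-ketol alone.

**19 ⇒ 18.** The C1'–O bond is re-formed (oxa-Michael sense), which turns the enone and the carbinol of 19 into the oxygen-bridged ketone 18. The gain is that C4' becomes a bridgehead tied to C1', so its configuration is a consequence of the bicycle. The forward β-elimination must break C1'–O and not C4'–O. This is guaranteed because in 18 only C3' is a carbonyl and it can enolise only towards C2'.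

**18 ⇒ 17 ⇒ 15 (through 16).** These are functional-group changes only. The glycol of 18 is the hydrolysed oxirane of 17 and its C3' ketone is the hydrolysed silyl enol ether. The oxirane is the reduced, ring-closed form of the bromo-formyl carbon of 15. A carbon bearing bromine and a formyl group is what a ketene-equivalent dienophile leaves behind, so this reaches the primary cycloadduct. Forward, the aldehyde must be reduced before the adduct can revert, and the acid step must come while the C4' oxygen is still an ether.

**15 ⇒ 11 + 14.** C4'–C5' and C6'–C1' are cut in a retro-[4+2]. This removes ring C, all three stereocentres and two skeletal bonds at once and leaves a flat furan and a three-carbon aldehyde. The forward step must control the dienophile face, the exo topology and the regiochemistry, and must outrun cycloreversion.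

**14 ⇒ 12.** The C–Br bond is removed; 14 is the bromination–dehydrobromination product of 12. The forward step only needs fresh material.

**11 ⇒ 10 ⇒ 8 (through 9).** First the O–Si bond is cut, then the ring O–C1' bond (hydration in reverse). 10 is the cyclodehydrated form of the hydroxy diketone 9, itself the desilylated 8. The gain is an open-chain 1,3-diketone. Forward, the acid must be mild enough for the prenyl alkene, and 10 must be silylated on oxygen.

**8 ⇒ 6 + 5 (through 7).** C2'–C3' is cut (Claisen-type). C1' and C2' come from the acetyl group of 6, and C3' and C4' from the carboxyl and α-carbon of 5. The forward acylation must avoid free, strongly basic enolates of 6, because its C4 is a Michael acceptor and its lactone is electrophilic.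

**5 ⇒ 4 ⇒ 2 + 3; 2 ⇒ 1.** The C4'–CH2(prenyl) bond is cut (enolate alkylation), then the ester and the silyl ether are traced back. The starting points are 1 and 3. The forward alkylation must be run cold so that C-alkylation is faster than silyl migration.

## Other disconnections considered

**Alternative 1:** Cut: C5'–C6', with the C4' oxygen bonded for a time to C6'.

- Forward key step: ring-expanding carbonylation of the 2,2-disubstituted oxirane A2 with [(salph)Al(THF)2][Co(CO)4] under CO. The aluminium cation activates the oxirane, tetracarbonylcobaltate opens it at the unsubstituted carbon C5', CO inserts, and the C4' alkoxide closes the four-membered lactone A1.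
- In its favour: C4' is not touched, so the configuration of A2 (reachable by Sharpless epoxidation of the 2-prenyl allylic alcohol, whose prenyl alkene is not allylic to the hydroxyl) would pass unchanged into A1. The aldol unit C4'–C5'–C6' is stored as a lactone that can neither dehydrate nor retro-aldolise. The step is atom-economic.
- Against it here: A1 holds only C3' (as CH2OSi), C4', C5', C6' and the prenyl group. C1', C2', the coumarin and ring C itself are all still to come. Acyl substitution at the lactone carbonyl by a C1' carbanion would compete with enolisation at C5' and with alkyl–oxygen cleavage or decarboxylation, which β,β-disubstituted β-lactones undergo readily. Once the lactone is opened, the elimination-prone tertiary β-hydroxy ketone must be carried in open-chain form. Cobalt hydride species could also move the prenyl double bond.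
- Comparison: in absolute stereocontrol this alternative is the better plan, because a dependable epoxidation replaces a cycloaddition that must deliver face, exo and regio selectivity on an untested diene. In mechanism the two are equal in idea: both hide the C4' oxygen in a strained ring (lactone here, ether bridge in 15). In structure the chosen plan is ahead, since 15 contains all six ring carbons and the closed ring while A1 contains none of the ring. In step economy the alternative is longer, because every remaining C–C bond of ring C needs its own step.

**Alternative 2:** Cut: the C1'=C2' double bond.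

- Forward key step: intramolecular Knoevenagel (aldol) condensation of the keto aldehyde A4 under a buffered secondary amine such as piperidinium acetate. The C1' methylene (α to the C6' ketone and allylic to coumarin C3=C4) adds to the C2' aldehyde and water is lost, giving A3, the triethylsilyl ether of 20.
- In its favour: ring C and the ene-dione appear together at the final oxidation level, so no redox adjustment follows ring closure. On this point it is better than the chosen plan, which spends four steps turning the bromo-formyl carbon into the C6' ketone. The conditions are mild and metal-free, and C4' is made beforehand and is not involved.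
- Against it here: A4 is a 2-oxo-aldehyde beside a quaternary silyloxy carbon and a second ketone. Hydrate and oligomer formation, a competing five-ring aldol of C1' onto the C3' ketone, and E1cB loss of silanol after enolisation towards C5' are all open. The amine can add to the ene-dione formed. The last operation would be removal of a silyl group from a β-silyloxy ketone with fluoride or acid, the conditions under which ring C is most likely to aromatise. The stereocentre must come from a separate sequence (for example through A1).
- Comparison: structurally both plans close ring C, but the chosen one forms two bonds and the stereocentre together, whereas this one forms one bond and no stereocentre. Mechanistically the condensation depends on one of several reversible aldol paths being preferred, while the cycloaddition has one productive path but can revert. In step economy the alternative is at best equal in the endgame and longer overall, because A4 needs a long linear synthesis.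

**Alternative 3:** Cut: C3'–C4'.

- Forward key step: intramolecular crossed benzoin reaction of the enal ketone A6 with a chiral triazolium-derived carbene and a mild base. The carbene adds to the C3' formyl group, the resulting acyl-anion equivalent adds to the C4' ketone, and the six-membered ring closes to give the tertiary α-ketol A5 (the C6' dimethyl ketal of 20).
- In its favour: the carbinol stereocentre and the α-ketol are made in one catalytic, redox-neutral step with the hydroxyl already free. In bond-forming efficiency at the stereocentre it is the equal of the chosen plan, and it is better in that nothing has to be unmasked at C4' afterwards. The ketal keeps C6' from promoting dehydration during the ring closure.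
- Against it here: the donor is an enal, and carbene adducts of enals tend to react as homoenolates (here at C1') or by internal redox instead of as acyl anions. The enal must have the C6' chain cis to the formyl group, the less stable geometry, which can isomerise under base. The β-keto ketal A6 can lose methanol by E1cB. The two groups on the ketone (prenyl CH2 and ring CH2) are sterically alike, so face selection rests on the catalyst alone. The final ketal hydrolysis is an acid step on the finished β-hydroxy ketone with a prenyl group next to a free hydroxyl.
- Comparison: structurally it forms one ring bond against two in the chosen step, but it sets the stereocentre just as directly. Mechanistically its chemoselectivity problem (acyl anion against homoenolate) is comparable in weight to the cycloaddition-against-Mukaiyama problem of the chosen plan. In step economy the ring closure and deprotection are shorter than steps 8–12, but the synthesis of A6 with a defined enal geometry would probably cancel this. The chosen plan also ends with a neutral step, which this one cannot.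

Key step: step 8

## Route

Step 1
Reactants: 1 methyl glycolate
Product: 2 methyl 2-[(tert-butyldimethylsilyl)oxy]acetate
Conditions: TBSCl, imidazole, DMF, 0 °C → rt
Reagents that add atoms: tert-butyldimethylsilyl chloride, CC(C)(C)[Si](C)(C)Cl
Why: Standard silyl ether formation on a primary alcohol with a silyl chloride and imidazole; the ether masks the hydroxyl during the enolate chemistry and is removed later in the step that closes the furanone.

Step 2
Reactants: 2 methyl 2-[(tert-butyldimethylsilyl)oxy]acetate; 3 prenyl bromide (1-bromo-3-methylbut-2-ene)
Product: 4 methyl 2-[(tert-butyldimethylsilyl)oxy]-5-methylhex-4-enoate (racemic)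
Conditions: LiN(iPr)2, THF, −78 °C; then 3, DMPU, −78 → −40 °C
Reagents that add atoms: none
Why: Alkylation of the lithium enolate of an α-silyloxy ester with a primary allylic bromide (SN2, so the prenyl unit is attached without allylic transposition), run at −78 °C so that C-alkylation outruns silyl migration and self-condensation. The new stereocentre forms as a racemate, which does not matter because this carbon becomes sp2 in 11.

Step 3
Reactants: 4 methyl 2-[(tert-butyldimethylsilyl)oxy]-5-methylhex-4-enoate
Product: 5 2-[(tert-butyldimethylsilyl)oxy]-5-methylhex-4-enoic acid (racemic)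
Conditions: LiOH·H2O, THF–MeOH–H2O, 0 °C → rt; 1 M HCl to pH 3–4
Reagents that add atoms: lithium hydroxide, [Li+].[OH-]
Why: Saponification of a methyl ester; the secondary silyl ether tolerates LiOH and a brief acidification to pH 3–4.

Step 4
Reactants: 5 2-[(tert-butyldimethylsilyl)oxy]-5-methylhex-4-enoic acid; 6 3-acetyl-7-methoxycoumarin (3-acetyl-7-methoxy-2H-chromen-2-one)
Product: 8 3-{4-[(tert-butyldimethylsilyl)oxy]-7-methyl-3-oxooct-6-enoyl}-7-methoxy-2H-chromen-2-one (racemic; largely enolised), via acid chloride 7 (not isolated)
Conditions: Me2C=C(Cl)NMe2, CH2Cl2, 0 °C → rt; then 6, MgBr2·OEt2 (2.5 equiv), i-Pr2NEt (3 equiv, slow addition), CH2Cl2, 0 °C → rt; cold 0.5 M HCl work-up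
Reagents that add atoms: none
Why: Soft-enolisation C-acylation of a methyl ketone by an acid chloride (crossed Claisen type): MgBr2 chelates the acetyl and lactone carbonyls of 6, a hindered amine then removes a methyl proton, and the magnesium enolate is acylated on carbon at once. Because no strong base is used and the enolate never accumulates, conjugate addition to C4 of a second coumarin and attack on the lactone should be suppressed, and the product sits as a magnesium chelate that resists a second acylation. The acid chloride is made with the α-chloroenamine under neutral conditions so that the silyl ether survives.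

Step 5
Reactants: 8 3-{4-[(tert-butyldimethylsilyl)oxy]-7-methyl-3-oxooct-6-enoyl}-7-methoxy-2H-chromen-2-one
Product: 10 5-(7-methoxy-2-oxo-2H-chromen-3-yl)-2-(3-methylbut-2-en-1-yl)furan-3(2H)-one (racemic), via hydroxy diketone 9 (not isolated)
Conditions: 48% aq. HF, MeCN, 0 °C → rt; then TsOH·H2O (cat.), CH2Cl2, rt
Reagents that add atoms: none
Why: Acidic desilylation frees the α'-hydroxy-1,3-diketone, whose hydroxyl adds to the distal, coumarin-bearing carbonyl (5-exo-trig) and loses water to give the vinylogous ester, the classical cyclodehydration route to 3(2H)-furanones. These acids are too weak or too dilute to protonate the prenyl alkene at a useful rate; 10 is kept under argon because 2-monosubstituted 3(2H)-furanones autoxidise at C2.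

Step 6
Reactants: 10 5-(7-methoxy-2-oxo-2H-chromen-3-yl)-2-(3-methylbut-2-en-1-yl)furan-3(2H)-one
Product: 11 3-{4-[(tert-butyldimethylsilyl)oxy]-5-(3-methylbut-2-en-1-yl)furan-2-yl}-7-methoxy-2H-chromen-2-one
Conditions: TBSOTf, Et3N, CH2Cl2, 0 °C
Reagents that add atoms: tert-butyldimethylsilyl trifluoromethanesulfonate, CC(C)(C)[Si](C)(C)OS(=O)(=O)C(F)(F)F
Why: O-Silylation of the furanone by silyl triflate/amine soft enolisation: loss of the C2 proton gives the aromatic 3-silyloxyfuran, a known conversion of 3(2H)-furanones. The product is acid-sensitive, so it is filtered through base-washed silica and used promptly.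

Step 7
Reactants: 12 acrolein
Product: 14 2-bromoacrolein (2-bromoprop-2-enal), via 2,3-dibromopropanal 13 (not isolated)
Conditions: Br2, CH2Cl2, −78 → 0 °C; then Et3N, 0 °C; distilled
Reagents that add atoms: bromine, BrBr
Why: Bromine adds across the alkene of acrolein and triethylamine removes HBr from the 2,3-dibromo aldehyde (E1cB), the standard bromination–dehydrobromination route to 2-bromoacrolein; it is used fresh because it polymerises.

Step 8
Reactants: 11 3-{4-[(tert-butyldimethylsilyl)oxy]-5-(3-methylbut-2-en-1-yl)furan-2-yl}-7-methoxy-2H-chromen-2-one; 14 2-bromoacrolein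
Product: 15 (1S,2R,4R)-2-bromo-5-[(tert-butyldimethylsilyl)oxy]-1-(7-methoxy-2-oxo-2H-chromen-3-yl)-4-(3-methylbut-2-en-1-yl)-7-oxabicyclo[2.2.1]hept-5-ene-2-carbaldehyde (formyl exo, bromine endo)
Conditions: (4S)-2-butyl-4-(1H-indol-3-ylmethyl)-3-(4-methylphenylsulfonyl)-1,3,2-oxazaborolidin-5-one (20 mol%, preformed from N-tosyl-(S)-tryptophan and BuB(OH)2), 14 (3 equiv), CH2Cl2, −78 °C; crude adduct kept cold and taken on at once
Reagents that add atoms: none
Why: Diels–Alder addition of a furan to 2-bromoacrolein under a tryptophan-derived N-sulfonyl oxazaborolidinone; the closest known reaction type is the same catalysed addition to unsubstituted furan. Boron binds the formyl oxygen of s-cis 14 and the indole ring stacks over one face of its C=C, so 11 can approach only the other face, which fixes C6' as (R). The addition is normal-demand and asynchronous: C4' of 11, the β-carbon of the silyl enol ether and the most nucleophilic terminus, bonds first to the CH2 of 14 and C1' then bonds to the brominated carbon on the same face of the furan, so the six-membered carbocycle is closed by a suprafacial [4+2] annulation and the furan oxygen becomes the one-atom bridge. C1' and C4' are created together and can only be cis across that bridge; their sense relative to C6' follows from the formyl-exo (bromine-endo) topology that 2-bromoacrolein prefers. The para regiochemistry (C3' and C6' 1,4-related) is secured by the 3-silyloxy group and reinforced by the acceptor-substituted coumarinyl terminus, which also disfavours the competing vinylfuran diene made up of the coumarin C3=C4 and furan C1'=C2' bonds. Three selectivities are needed at once (dienophile face, exo topology, regiochemistry), because once C6' is later made sp2 an endo adduct from the same dienophile face would lead to the enantiomer of 20; the minor diastereomer is therefore removed at 17. Cycloaddition must also beat Mukaiyama-type 1,2- or 1,4-addition of the silyl enol ether, for which the low temperature, the tight s-cis complex and the bulky silyl group are relied on. The adduct is not stored but reduced at once in step 9, since furan adducts carrying a formyl group revert easily.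

Step 9
Reactants: 15 (1S,2R,4R)-2-bromo-5-[(tert-butyldimethylsilyl)oxy]-1-(7-methoxy-2-oxo-2H-chromen-3-yl)-4-(3-methylbut-2-en-1-yl)-7-oxabicyclo[2.2.1]hept-5-ene-2-carbaldehyde
Product: 17 3-[(1S,2R,4R)-5-[(tert-butyldimethylsilyl)oxy]-4-(3-methylbut-2-en-1-yl)spiro[7-oxabicyclo[2.2.1]hept-5-ene-2,2'-oxiran]-1-yl]-7-methoxy-2H-chromen-2-one (oxirane oxygen exo), via bromohydrin 16 (not isolated)
Conditions: NaBH4, THF–MeOH, −78 → −30 °C; then K2CO3, MeOH, 0 °C → rt; chromatography (removes the endo-formyl-derived diastereomer)
Reagents that add atoms: none
Why: Borohydride 1,2-reduction of the aldehyde gives the bromohydrin and removes the acceptor group that makes cycloreversion easy, and the coumarin lactone is not attacked at this temperature. Carbonate then closes the oxirane by intramolecular Williamson substitution (3-exo-tet) with inversion at C6'; C1' and C4' are untouched.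

Step 10
Reactants: 17 3-[(1S,2R,4R)-5-[(tert-butyldimethylsilyl)oxy]-4-(3-methylbut-2-en-1-yl)spiro[7-oxabicyclo[2.2.1]hept-5-ene-2,2'-oxiran]-1-yl]-7-methoxy-2H-chromen-2-one
Product: 18 (1R,4S,5R)-5-hydroxy-5-(hydroxymethyl)-4-(7-methoxy-2-oxo-2H-chromen-3-yl)-1-(3-methylbut-2-en-1-yl)-7-oxabicyclo[2.2.1]heptan-2-one
Conditions: HClO4 (0.1 M) in THF–H2O 3:1, 0 °C → rt
Reagents that add atoms: water, O
Why: Acid-catalysed hydrolysis of a 2,2-disubstituted oxirane (water is expected at the primary carbon, because ionisation at C6' is disfavoured by the adjacent ether oxygen and the bicyclic frame) together with hydrolysis of the silyl enol ether to the C3' ketone. The C4' oxygen is still an ether here, so the prenyl group has no free hydroxyl to cyclise onto, and the configuration at C6' is of no consequence because this carbon becomes a carbonyl in step 12.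

Step 11
Reactants: 18 (1R,4S,5R)-5-hydroxy-5-(hydroxymethyl)-4-(7-methoxy-2-oxo-2H-chromen-3-yl)-1-(3-methylbut-2-en-1-yl)-7-oxabicyclo[2.2.1]heptan-2-one
Product: 19 3-[(4R,6S)-4,6-dihydroxy-6-(hydroxymethyl)-4-(3-methylbut-2-en-1-yl)-3-oxocyclohex-1-en-1-yl]-7-methoxy-2H-chromen-2-one
Conditions: DBU (0.3 equiv), CH2Cl2, 0 °C
Reagents that add atoms: none
Why: E1cB (retro-oxa-Michael) opening of a 7-oxabicyclo[2.2.1]heptan-2-one: the C3' ketone can enolise only towards C2', and this enolate expels the bridging oxygen from C1' with release of ring strain, giving the C1'=C2' enone and the C4' carbinol with its C–O bond, and hence its configuration, intact. Because C6' is not yet a carbonyl, opening in the other direction (loss of the oxygen from C4') is impossible.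

Step 12
Reactants: 19 3-[(4R,6S)-4,6-dihydroxy-6-(hydroxymethyl)-4-(3-methylbut-2-en-1-yl)-3-oxocyclohex-1-en-1-yl]-7-methoxy-2H-chromen-2-one
Product: 20 3-[(4R)-4-hydroxy-4-(3-methylbut-2-en-1-yl)-3,6-dioxocyclohex-1-en-1-yl]-7-methoxy-2H-chromen-2-one
Conditions: NaIO4 (1.1 equiv), THF–pH 7 phosphate buffer, 0 °C
Reagents that add atoms: none
Why: Periodate (Malaprade) cleavage of the tertiary/primary 1,2-diol gives the C6' ketone and formaldehyde at neutral pH and 0 °C, where the new β-hydroxy ketone should not dehydrate to the quinone. The tertiary α-ketol at C3'/C4' is cleaved far more slowly than a vicinal diol, so about one equivalent is used and the reaction is stopped when 19 is consumed; no stereocentre is touched.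

## Compound list

1 | methyl glycolate (methyl 2-hydroxyacetate) | COC(=O)CO | starting material
2 | methyl 2-[(tert-butyldimethylsilyl)oxy]acetate | COC(=O)CO[Si](C)(C)C(C)(C)C | intermediate
3 | prenyl bromide (1-bromo-3-methylbut-2-ene) | CC(C)=CCBr | starting material
4 | methyl 2-[(tert-butyldimethylsilyl)oxy]-5-methylhex-4-enoate (racemic) | COC(=O)C(CC=C(C)C)O[Si](C)(C)C(C)(C)C | intermediate
5 | 2-[(tert-butyldimethylsilyl)oxy]-5-methylhex-4-enoic acid (racemic) | OC(=O)C(CC=C(C)C)O[Si](C)(C)C(C)(C)C | intermediate
6 | 3-acetyl-7-methoxycoumarin (3-acetyl-7-methoxy-2H-chromen-2-one) | COc1ccc2cc(C(C)=O)c(=O)oc2c1 | starting material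
7 | 2-[(tert-butyldimethylsilyl)oxy]-5-methylhex-4-enoyl chloride (racemic; not isolated) | ClC(=O)C(CC=C(C)C)O[Si](C)(C)C(C)(C)C | intermediate
8 | 3-{4-[(tert-butyldimethylsilyl)oxy]-7-methyl-3-oxooct-6-enoyl}-7-methoxy-2H-chromen-2-one (racemic) | COc1ccc2cc(C(=O)CC(=O)C(CC=C(C)C)O[Si](C)(C)C(C)(C)C)c(=O)oc2c1 | intermediate
9 | 3-(4-hydroxy-7-methyl-3-oxooct-6-enoyl)-7-methoxy-2H-chromen-2-one (racemic; not isolated) | COc1ccc2cc(C(=O)CC(=O)C(O)CC=C(C)C)c(=O)oc2c1 | intermediate
10 | 5-(7-methoxy-2-oxo-2H-chromen-3-yl)-2-(3-methylbut-2-en-1-yl)furan-3(2H)-one (racemic) | COc1ccc2cc(C3=CC(=O)C(CC=C(C)C)O3)c(=O)oc2c1 | intermediate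
11 | 3-{4-[(tert-butyldimethylsilyl)oxy]-5-(3-methylbut-2-en-1-yl)furan-2-yl}-7-methoxy-2H-chromen-2-one | CC(C)=CCc1oc(-c2cc3ccc(OC)cc3oc2=O)cc1O[Si](C)(C)C(C)(C)C | intermediate
12 | acrolein (prop-2-enal) | C=CC=O | starting material
13 | 2,3-dibromopropanal (racemic; not isolated) | O=CC(Br)CBr | intermediate
14 | 2-bromoacrolein (2-bromoprop-2-enal) | C=C(Br)C=O | intermediate
15 | (1S,2R,4R)-2-bromo-5-[(tert-butyldimethylsilyl)oxy]-1-(7-methoxy-2-oxo-2H-chromen-3-yl)-4-(3-methylbut-2-en-1-yl)-7-oxabicyclo[2.2.1]hept-5-ene-2-carbaldehyde | C1=C(O[Si](C)(C)C(C)(C)C)[C@@]2(CC=C(C)C)C[C@](Br)(C=O)[C@]1(c3cc4ccc(OC)cc4oc3=O)O2 | intermediate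
16 | 3-[(1S,2S,4R)-2-bromo-5-[(tert-butyldimethylsilyl)oxy]-2-(hydroxymethyl)-4-(3-methylbut-2-en-1-yl)-7-oxabicyclo[2.2.1]hept-5-en-1-yl]-7-methoxy-2H-chromen-2-one (not isolated) | C1=C(O[Si](C)(C)C(C)(C)C)[C@@]2(CC=C(C)C)C[C@](Br)(CO)[C@]1(c3cc4ccc(OC)cc4oc3=O)O2 | intermediate
17 | 3-[(1S,2R,4R)-5-[(tert-butyldimethylsilyl)oxy]-4-(3-methylbut-2-en-1-yl)spiro[7-oxabicyclo[2.2.1]hept-5-ene-2,2'-oxiran]-1-yl]-7-methoxy-2H-chromen-2-one | C1=C(O[Si](C)(C)C(C)(C)C)[C@@]2(CC=C(C)C)C[C@@]3(CO3)[C@]1(c4cc5ccc(OC)cc5oc4=O)O2 | intermediate
18 | (1R,4S,5R)-5-hydroxy-5-(hydroxymethyl)-4-(7-methoxy-2-oxo-2H-chromen-3-yl)-1-(3-methylbut-2-en-1-yl)-7-oxabicyclo[2.2.1]heptan-2-one | C1C(=O)[C@@]2(CC=C(C)C)C[C@@](O)(CO)[C@]1(c3cc4ccc(OC)cc4oc3=O)O2 | intermediate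
19 | 3-[(4R,6S)-4,6-dihydroxy-6-(hydroxymethyl)-4-(3-methylbut-2-en-1-yl)-3-oxocyclohex-1-en-1-yl]-7-methoxy-2H-chromen-2-one | COc1ccc2cc(C3=CC(=O)[C@@](O)(CC=C(C)C)C[C@@]3(O)CO)c(=O)oc2c1 | intermediate
20 | 3-[(4R)-4-hydroxy-4-(3-methylbut-2-en-1-yl)-3,6-dioxocyclohex-1-en-1-yl]-7-methoxy-2H-chromen-2-one | COc1ccc2cc(C3=CC(=O)[C@@](O)(CC=C(C)C)CC3=O)c(=O)oc2c1 | target

## Step count and least certain steps

Total: 12 steps. Longest linear sequence: 11 steps (1 → 2 → 4 → 5 → 8 → 10 → 11 → 15 → 17 → 18 → 19 → 20). Step 7 is a one-step side branch.

**Step 8 (key step).** Three things are most likely to go wrong.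
- Cycloreversion during the reaction or work-up, because the adduct has two fully substituted bridgeheads next to a quaternary carbon and is stabilised only once the aldehyde is reduced.
- Addition through an open, stepwise transition state (Mukaiyama aldol at the formyl carbon, or conjugate addition without ring closure). This would lose the ring and also the link between the face control on the dienophile and the configuration at C4'.
- Slow turnover because the coumarin carbonyl competes with the aldehyde for boron.

The sense of induction is inferred by analogy with simpler dienes and has to be checked on the first adduct; the catalyst from (R)-tryptophan is the remedy if it is opposite.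

Fallback, from 11 and 14, back at 16: the cycloaddition is run without any Lewis acid (concentrated CH2Cl2 solution at −20 to 0 °C, or 10–12 kbar at room temperature), which removes the Mukaiyama pathways. Under these conditions 15 forms together with its mirror-image adduct F1. NaBH4 in MeOH is added to the same flask so that each adduct molecule is reduced before it can revert, giving 16 together with its mirror-image bromohydrin F2. The exo-formyl series is separated from the endo series on silica, and the enantiomers are resolved by preparative chromatography on a polysaccharide chiral stationary phase. 16 re-enters the route at the carbonate treatment of step 9.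

**Step 4.** The likely failure is self-condensation of 6 by conjugate addition of its enolate to C4 of a second molecule, or O-acylation, because 3-acylcoumarins are strong Michael acceptors.

Fallback, from 4 and 6, back at 8: ester 4 is reduced (i-Bu2AlH, CH2Cl2, −78 °C) to 2-[(tert-butyldimethylsilyl)oxy]-5-methylhex-4-enal F3. 6 is converted (TMSOTf, Et3N, CH2Cl2, 0 °C) into its silyl enol ether, 7-methoxy-3-[1-(trimethylsilyloxy)ethenyl]-2H-chromen-2-one F4. Mukaiyama aldol addition of F4 to F3 (BF3·OEt2, CH2Cl2, −78 °C) gives 3-{4-[(tert-butyldimethylsilyl)oxy]-3-hydroxy-7-methyloct-6-enoyl}-7-methoxy-2H-chromen-2-one F5 as a diastereomer mixture. Dess–Martin oxidation of F5 gives 8. No free enolate of 6 is present at any point.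

**Step 10.** The likely failures are hydration of the prenyl alkene during a slow epoxide hydrolysis, or a cationic skeletal shift at C6' if the oxirane ionises instead of being attacked at its primary carbon. A premature acid-induced opening of the bridge would only anticipate step 11.

Fallback, from 17, back at 19: the oxirane is opened at its primary carbon by acetate (CsOAc, DMF, 60–70 °C; SN2, no cation) to the hydroxy acetate, [(1S,2R,4R)-5-[(tert-butyldimethylsilyl)oxy]-2-hydroxy-1-(7-methoxy-2-oxo-2H-chromen-3-yl)-4-(3-methylbut-2-en-1-yl)-7-oxabicyclo[2.2.1]hept-5-en-2-yl]methyl acetate F6. K2CO3 in MeOH at 0 °C removes the acetyl group to give the diol that still carries the silyl enol ether, 3-[(1S,2R,4R)-5-[(tert-butyldimethylsilyl)oxy]-2-hydroxy-2-(hydroxymethyl)-4-(3-methylbut-2-en-1-yl)-7-oxabicyclo[2.2.1]hept-5-en-1-yl]-7-methoxy-2H-chromen-2-one F7. Bu4NF (THF, 0 °C) then liberates the C3' enolate, which expels the bridging oxygen from C1' and gives 19 directly. Any enol ether lost early gives 18, which the fluoride also converts into 19.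

**Step 11.** The likely failures are base-mediated: 1,6-addition of the primary hydroxyl to coumarin C4, acyloin shift of the new α-ketol, or trans-lactonisation of the coumarin by the neighbouring hydroxyls.

Fallback, from 18, back at 19: 18 is treated with TMSOTf and Et3N (CH2Cl2, −20 → 0 °C). Silylation of both hydroxyls, formation of the C2'/C3' silyl enol ether and Lewis-acid-assisted cleavage of the C1'–O bond give the tris(trimethylsilyl) ether of 19, 7-methoxy-3-[(4R,6S)-4-(3-methylbut-2-en-1-yl)-3-oxo-4,6-bis(trimethylsilyloxy)-6-[(trimethylsilyloxy)methyl]cyclohex-1-en-1-yl]-2H-chromen-2-one F8. Brief methanolysis (citric acid, MeOH, 0 °C) removes the three silyl groups and returns 19 without a free alkoxide having been present.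

## Further compounds

F1 | step 8 | (1R,2S,4S)-2-bromo-5-[(tert-butyldimethylsilyl)oxy]-1-(7-methoxy-2-oxo-2H-chromen-3-yl)-4-(3-methylbut-2-en-1-yl)-7-oxabicyclo[2.2.1]hept-5-ene-2-carbaldehyde (mirror image of 15) | C1=C(O[Si](C)(C)C(C)(C)C)[C@]2(CC=C(C)C)C[C@@](Br)(C=O)[C@@]1(c3cc4ccc(OC)cc4oc3=O)O2
F2 | step 8 | 3-[(1R,2R,4S)-2-bromo-5-[(tert-butyldimethylsilyl)oxy]-2-(hydroxymethyl)-4-(3-methylbut-2-en-1-yl)-7-oxabicyclo[2.2.1]hept-5-en-1-yl]-7-methoxy-2H-chromen-2-one (mirror image of 16) | C1=C(O[Si](C)(C)C(C)(C)C)[C@]2(CC=C(C)C)C[C@@](Br)(CO)[C@@]1(c3cc4ccc(OC)cc4oc3=O)O2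
F3 | step 4 | 2-[(tert-butyldimethylsilyl)oxy]-5-methylhex-4-enal (racemic) | O=CC(CC=C(C)C)O[Si](C)(C)C(C)(C)C
F4 | step 4 | 7-methoxy-3-[1-(trimethylsilyloxy)ethenyl]-2H-chromen-2-one | COc1ccc2cc(C(=C)O[Si](C)(C)C)c(=O)oc2c1
F5 | step 4 | 3-{4-[(tert-butyldimethylsilyl)oxy]-3-hydroxy-7-methyloct-6-enoyl}-7-methoxy-2H-chromen-2-one (mixture of diastereomers) | COc1ccc2cc(C(=O)CC(O)C(CC=C(C)C)O[Si](C)(C)C(C)(C)C)c(=O)oc2c1
F6 | step 10 | [(1S,2R,4R)-5-[(tert-butyldimethylsilyl)oxy]-2-hydroxy-1-(7-methoxy-2-oxo-2H-chromen-3-yl)-4-(3-methylbut-2-en-1-yl)-7-oxabicyclo[2.2.1]hept-5-en-2-yl]methyl acetate | C1=C(O[Si](C)(C)C(C)(C)C)[C@@]2(CC=C(C)C)C[C@@](O)(COC(C)=O)[C@]1(c3cc4ccc(OC)cc4oc3=O)O2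
F7 | step 10 | 3-[(1S,2R,4R)-5-[(tert-butyldimethylsilyl)oxy]-2-hydroxy-2-(hydroxymethyl)-4-(3-methylbut-2-en-1-yl)-7-oxabicyclo[2.2.1]hept-5-en-1-yl]-7-methoxy-2H-chromen-2-one | C1=C(O[Si](C)(C)C(C)(C)C)[C@@]2(CC=C(C)C)C[C@@](O)(CO)[C@]1(c3cc4ccc(OC)cc4oc3=O)O2
F8 | step 11 | 7-methoxy-3-[(4R,6S)-4-(3-methylbut-2-en-1-yl)-3-oxo-4,6-bis(trimethylsilyloxy)-6-[(trimethylsilyloxy)methyl]cyclohex-1-en-1-yl]-2H-chromen-2-one | COc1ccc2cc(C3=CC(=O)[C@@](O[Si](C)(C)C)(CC=C(C)C)C[C@@]3(O[Si](C)(C)C)CO[Si](C)(C)C)c(=O)oc2c1
A1 | alternative 1 | (4R)-4-{[(tert-butyldimethylsilyl)oxy]methyl}-4-(3-methylbut-2-en-1-yl)oxetan-2-one | CC(C)(C)[Si](C)(C)OC[C@@]1(CC=C(C)C)CC(=O)O1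
A2 | alternative 1 | (R)-tert-butyldimethyl{[2-(3-methylbut-2-en-1-yl)oxiran-2-yl]methoxy}silane | CC(C)(C)[Si](C)(C)OC[C@@]1(CC=C(C)C)CO1
A3 | alternative 2 | 7-methoxy-3-[(4R)-4-(3-methylbut-2-en-1-yl)-3,6-dioxo-4-[(triethylsilyl)oxy]cyclohex-1-en-1-yl]-2H-chromen-2-one | COc1ccc2cc(C3=CC(=O)[C@@](O[Si](CC)(CC)CC)(CC=C(C)C)CC3=O)c(=O)oc2c1
A4 | alternative 2 | (3R)-6-(7-methoxy-2-oxo-2H-chromen-3-yl)-3-(3-methylbut-2-en-1-yl)-2,5-dioxo-3-[(triethylsilyl)oxy]hexanal | COc1ccc2cc(CC(=O)C[C@](O[Si](CC)(CC)CC)(CC=C(C)C)C(=O)C=O)c(=O)oc2c1
A5 | alternative 3 | 3-[(4R)-4-hydroxy-6,6-dimethoxy-4-(3-methylbut-2-en-1-yl)-3-oxocyclohex-1-en-1-yl]-7-methoxy-2H-chromen-2-one | COc1ccc2cc(C3=CC(=O)[C@@](O)(CC=C(C)C)CC3(OC)OC)c(=O)oc2c1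
A6 | alternative 3 | (2Z)-4,4-dimethoxy-3-(7-methoxy-2-oxo-2H-chromen-3-yl)-9-methyl-6-oxodeca-2,8-dienal | O=C/C=C(/c1cc2ccc(OC)cc2oc1=O)C(OC)(OC)CC(=O)CC=C(C)C
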